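**Plan**
1. Retrosynthetic cuts, in order: (i) C4–CH2Ar, back to a benzylic nucleophile and an oxolan-3-one; (ii) the C4 carbonyl, back to a C3=C4 alkene; (iii) the ring bonds O1–C2 and C3–C4 together, back to a cinnamaldehyde and glycolaldehyde.
2. Enabling feature: aryl–C2–C3–CH2OH of the oxolane is a cinnamaldehyde chain (β-carbon, α-carbon, CHO), and O1–C5–C4 with its oxygen on C4 is a glycolaldehyde unit, so the ring is their oxa-Michael/aldol [3+2] adduct.
3. Forward: Wittig enal synthesis; amine-catalysed domino oxa-Michael/aldol condensation closes the only ring as a 2,5-dihydrofuran-3-carbaldehyde (helpers: the formyl group and the C3=C4 bond); CHO to CH2OTBS; hydroboration–oxidation and oxidation to the ketone; CeCl3-mediated benzyl Grignard addition; desilylation; hydrogenolysis.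
4. Stereochemistry: C2 from the diarylprolinol silyl ether catalyst; C3 by hydroboration anti to the C2 aryl group (2,3-cis); C4 by benzyl addition anti to both cis substituents.

Key step: step 2

Remark: the text uses O1, C2 (aryl-bearing), C3 (CH2OH-bearing), C4 (carbinol) and C5 (CH2) for the ring atoms of every intermediate, while the systematic names number by rule. The descriptor at C2 reads S in 7–9 and R elsewhere for the same spatial arrangement, because the CIP priority of C3 changes. Glycolaldehyde is used as its commercial dimer.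

**Step 1**
Reactants: 1 3,4-bis(benzyloxy)benzaldehyde; 2 (triphenylphosphoranylidene)acetaldehyde
Product: 3 (E)-3-[3,4-bis(benzyloxy)phenyl]prop-2-enal
Conditions: toluene, 80 °C
Reagents that add atoms: none
Why: Wittig olefination with the stabilised formyl ylide gives the (E)-enal selectively, and a slight excess of 1 keeps a second homologation of 3 low.

**Step 2**
Reactants: 3 (E)-3-[3,4-bis(benzyloxy)phenyl]prop-2-enal; 4 glycolaldehyde dimer (1,4-dioxane-2,5-diol)
Product: 7 (2S)-2-[3,4-bis(benzyloxy)phenyl]-2,5-dihydrofuran-3-carbaldehyde, via glycolaldehyde 5 (not isolated), via aldol adduct 6 (not isolated)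
Conditions: (R)-α,α-diphenylprolinol trimethylsilyl ether (20 mol %), PhCO2H (20 mol %), CHCl3, rt → 40 °C
Reagents that add atoms: none
Why: Proposed new method: the (R)-amine condenses with 3 to the (E)-iminium ion, the hydroxyl group of 5 (released from 4) adds to its β-carbon (O1–C2), the resulting enamine attacks the tethered aldehyde carbon (C3–C4) to give iminium-bound 6, and loss of water from 6 through the conjugated iminium ion followed by hydrolysis gives 7 and returns the amine. The closest known reaction type is the iminium–enamine domino oxa-Michael/aldol condensation of enals with salicylaldehydes and with α-hydroxy ketones, and its sulfur counterpart with the dimer of mercaptoacetaldehyde; an aliphatic α-hydroxy aldehyde as the partner is the untested element. The oxolane ring closes in the aldol step by a 5-(enolexo)-exo-trig attack of the enamine carbon C3 on the aldehyde carbon C4. C2 is the only stereocentre that survives and is set in the oxa-Michael step: the CPh2(OTMS) group of the (R)-catalyst covers the Si face of the β-carbon of the s-trans (E)-iminium ion, so oxygen should enter from the Re face (descriptor S in 7), while the configurations at C3 and C4 of 6 are erased by the dehydration. The step needs O- rather than C-attack of glycolaldehyde (through its own enamine), 1,4- rather than 1,2-addition and a clean dehydration; these rest on the fact that only the O-adduct holds an enamine in reach of an aldehyde for five-ring closure and can drain irreversibly into the conjugated enal, while the slow opening of dimer 4 keeps free 5 scarce and the acid co-catalyst speeds iminium turnover and elimination.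

**Step 3**
Reactants: 7 (2S)-2-[3,4-bis(benzyloxy)phenyl]-2,5-dihydrofuran-3-carbaldehyde
Product: 8 [(2S)-2-[3,4-bis(benzyloxy)phenyl]-2,5-dihydrofuran-3-yl]methanol
Conditions: NaBH4, CeCl3·7H2O, MeOH, 0 °C
Reagents that add atoms: none
Why: Luche reduction gives clean 1,2-reduction of the enal to the allylic alcohol and leaves the C3=C4 bond and the C2 stereocentre untouched.

**Step 4**
Reactants: 8 [(2S)-2-[3,4-bis(benzyloxy)phenyl]-2,5-dihydrofuran-3-yl]methanol
Product: 9 tert-butyl{[(2S)-2-[3,4-bis(benzyloxy)phenyl]-2,5-dihydrofuran-3-yl]methoxy}dimethylsilane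
Conditions: TBSCl, imidazole, CH2Cl2, 0 °C → rt
Reagents that add atoms: tert-butyldimethylsilyl chloride, CC(C)(C)[Si](C)(C)Cl
Why: Standard silylation of a primary alcohol; the TBS ether keeps a free O–H away from the borane and the benzylic nucleophile and is a poor leaving group β to the later ketone.

**Step 5**
Reactants: 9 tert-butyl{[(2S)-2-[3,4-bis(benzyloxy)phenyl]-2,5-dihydrofuran-3-yl]methoxy}dimethylsilane
Product: 11 (3S,4S,5R)-5-[3,4-bis(benzyloxy)phenyl]-4-{[(tert-butyldimethylsilyl)oxy]methyl}oxolan-3-ol, via alkylborane 10 (not isolated)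
Conditions: BH3·THF, THF, 0 °C → rt; then NaOH, H2O2, H2O, 0 °C
Reagents that add atoms: hydrogen peroxide, OO (the new oxygen on C4); borane–THF, [BH3-][O+]1CCCC1 (boron of intermediate 10 only)
Why: Hydroboration–oxidation: syn addition of H–B should put boron on the less substituted C4 and hydrogen on C3 from the face opposite the C2 aryl group, which sets C3 with CH2OTBS cis to aryl, and oxidation with retention gives the C4 alcohol, whose configuration is removed in step 6.

**Step 6**
Reactants: 11 (3S,4S,5R)-5-[3,4-bis(benzyloxy)phenyl]-4-{[(tert-butyldimethylsilyl)oxy]methyl}oxolan-3-ol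
Product: 12 (4R,5R)-5-[3,4-bis(benzyloxy)phenyl]-4-{[(tert-butyldimethylsilyl)oxy]methyl}oxolan-3-one
Conditions: Dess–Martin periodinane, pyridine, CH2Cl2, 0 °C → rt
Reagents that add atoms: none
Why: Dess–Martin oxidation of the secondary alcohol under buffered, non-basic conditions should give the ketone without enolisation of the adjacent cis-configured C3 or β-elimination of the ring oxygen, and 12 is carried on without chromatography.

**Step 7**
Reactants: 12 (4R,5R)-5-[3,4-bis(benzyloxy)phenyl]-4-{[(tert-butyldimethylsilyl)oxy]methyl}oxolan-3-one; 13 4-(chloromethyl)-1,2-dimethoxybenzene (3,4-dimethoxybenzyl chloride)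
Product: 15 (3R,4R,5R)-5-[3,4-bis(benzyloxy)phenyl]-4-{[(tert-butyldimethylsilyl)oxy]methyl}-3-(3,4-dimethoxybenzyl)oxolan-3-ol, via benzylic Grignard reagent 14 (not isolated)
Conditions: 13, Mg, THF, 0 °C; then CeCl3, THF, −78 °C; then 12, −78 °C; aq NH4Cl
Reagents that add atoms: none
Why: CeCl3-mediated Grignard 1,2-addition uses the weakly basic reagent formed from 14 and CeCl3, which should outrun enolisation, and the nucleophile attacks C4 from the face opposite the cis CH2OTBS (C3) and aryl (C2) groups, so the tertiary hydroxyl ends cis to both, as in the target.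

**Step 8**
Reactants: 15 (3R,4R,5R)-5-[3,4-bis(benzyloxy)phenyl]-4-{[(tert-butyldimethylsilyl)oxy]methyl}-3-(3,4-dimethoxybenzyl)oxolan-3-ol
Product: 16 (3R,4R,5R)-5-[3,4-bis(benzyloxy)phenyl]-3-(3,4-dimethoxybenzyl)-4-(hydroxymethyl)oxolan-3-ol
Conditions: TBAF, THF, 0 °C → rt
Reagents that add atoms: none
Why: Fluoride-induced desilylation of the primary TBS ether; the benzyl ethers, the tertiary alcohol and the stereocentres are inert.

**Step 9**
Reactants: 16 (3R,4R,5R)-5-[3,4-bis(benzyloxy)phenyl]-3-(3,4-dimethoxybenzyl)-4-(hydroxymethyl)oxolan-3-ol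
Product: 17 (3R,4R,5R)-5-(3,4-dihydroxyphenyl)-3-(3,4-dimethoxybenzyl)-4-(hydroxymethyl)oxolan-3-ol
Conditions: H2 (1 atm), 10% Pd/C, EtOAc–MeOH, rt
Reagents that add atoms: none
Why: Hydrogenolysis of the two aryl benzyl ethers is much faster than cleavage of the cyclic benzylic C2–O1 ether, so stopping after uptake of two equivalents of H2 should free the catechol with all three stereocentres intact.

**Compound list**
1 | 3,4-bis(benzyloxy)benzaldehyde | O=Cc1ccc(OCc2ccccc2)c(OCc2ccccc2)c1 | starting material
2 | (triphenylphosphoranylidene)acetaldehyde | O=CC=P(c1ccccc1)(c1ccccc1)c1ccccc1 | starting material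
3 | (E)-3-[3,4-bis(benzyloxy)phenyl]prop-2-enal | O=C/C=C/c1ccc(OCc2ccccc2)c(OCc2ccccc2)c1 | intermediate
4 | glycolaldehyde dimer (1,4-dioxane-2,5-diol) | OC1COC(O)CO1 | starting material
5 | glycolaldehyde (2-hydroxyacetaldehyde) | OCC=O | intermediate (not isolated)
6 | (2R)-2-[3,4-bis(benzyloxy)phenyl]-4-hydroxyoxolane-3-carbaldehyde, aldol adduct, ring C3 and C4 undefined | O=CC1C(O)CO[C@H]1c1ccc(OCc2ccccc2)c(OCc2ccccc2)c1 | intermediate (not isolated)
7 | (2S)-2-[3,4-bis(benzyloxy)phenyl]-2,5-dihydrofuran-3-carbaldehyde | O=CC1=CCO[C@H]1c1ccc(OCc2ccccc2)c(OCc2ccccc2)c1 | intermediate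
8 | [(2S)-2-[3,4-bis(benzyloxy)phenyl]-2,5-dihydrofuran-3-yl]methanol | OCC1=CCO[C@H]1c1ccc(OCc2ccccc2)c(OCc2ccccc2)c1 | intermediate
9 | tert-butyl{[(2S)-2-[3,4-bis(benzyloxy)phenyl]-2,5-dihydrofuran-3-yl]methoxy}dimethylsilane | CC(C)(C)[Si](C)(C)OCC1=CCO[C@H]1c1ccc(OCc2ccccc2)c(OCc2ccccc2)c1 | intermediate
10 | [(3S,4R,5R)-5-[3,4-bis(benzyloxy)phenyl]-4-{[(tert-butyldimethylsilyl)oxy]methyl}oxolan-3-yl]borane, drawn as the monoalkylborane (boron trans to CH2OTBS and aryl) | B[C@@H]1CO[C@@H](c2ccc(OCc3ccccc3)c(OCc3ccccc3)c2)[C@H]1CO[Si](C)(C)C(C)(C)C | intermediate (not isolated)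
11 | (3S,4S,5R)-5-[3,4-bis(benzyloxy)phenyl]-4-{[(tert-butyldimethylsilyl)oxy]methyl}oxolan-3-ol | O[C@@H]1CO[C@@H](c2ccc(OCc3ccccc3)c(OCc3ccccc3)c2)[C@H]1CO[Si](C)(C)C(C)(C)C | intermediate
12 | (4R,5R)-5-[3,4-bis(benzyloxy)phenyl]-4-{[(tert-butyldimethylsilyl)oxy]methyl}oxolan-3-one | O=C1CO[C@@H](c2ccc(OCc3ccccc3)c(OCc3ccccc3)c2)[C@H]1CO[Si](C)(C)C(C)(C)C | intermediate
13 | 4-(chloromethyl)-1,2-dimethoxybenzene (3,4-dimethoxybenzyl chloride) | COc1ccc(CCl)cc1OC | starting material
14 | (3,4-dimethoxybenzyl)magnesium chloride | COc1ccc(C[Mg]Cl)cc1OC | intermediate (not isolated)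
15 | (3R,4R,5R)-5-[3,4-bis(benzyloxy)phenyl]-4-{[(tert-butyldimethylsilyl)oxy]methyl}-3-(3,4-dimethoxybenzyl)oxolan-3-ol | COc1ccc(C[C@]2(O)CO[C@@H](c3ccc(OCc4ccccc4)c(OCc4ccccc4)c3)[C@H]2CO[Si](C)(C)C(C)(C)C)cc1OC | intermediate
16 | (3R,4R,5R)-5-[3,4-bis(benzyloxy)phenyl]-3-(3,4-dimethoxybenzyl)-4-(hydroxymethyl)oxolan-3-ol | COc1ccc(C[C@]2(O)CO[C@@H](c3ccc(OCc4ccccc4)c(OCc4ccccc4)c3)[C@H]2CO)cc1OC | intermediate
17 | (3R,4R,5R)-5-(3,4-dihydroxyphenyl)-3-(3,4-dimethoxybenzyl)-4-(hydroxymethyl)oxolan-3-ol | COc1ccc(C[C@]2(O)CO[C@@H](c3ccc(O)c(O)c3)[C@H]2CO)cc1OC | target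

**Step count and risks**
Total steps: 9. Longest linear sequence: 9 steps (1 → 17).

Steps most likely to fail:

1. Step 2. The aliphatic hydroxyl may add too slowly to the iminium ion, so that glycolaldehyde is consumed as an enamine donor or by self-aldolisation. The reversible oxa-Michael step may erode the enantiomeric purity, and dienamine formation from the product may lead to isomerisation of the ring alkene. Fallback with known chemistry, from aldehyde 1 to ketone 12 (it also replaces steps 1 and 3–6): (R)-4-benzyloxazolidin-2-one is N-acylated with the pivaloyl mixed anhydride of 3-[(tert-butyldimethylsilyl)oxy]propanoic acid (PivCl, Et3N, LiCl, THF) to give (R)-4-benzyl-3-{3-[(tert-butyldimethylsilyl)oxy]propanoyl}oxazolidin-2-one F1. Its (Z)-boron enolate (Bu2BOTf, i-Pr2NEt, CH2Cl2, −78 → 0 °C) adds to 1 in an Evans syn-aldol reaction to give the (2R,3R)-aldol imide F2, whose carbinol and α-carbons are the later C2 and C3 in the cis sense. LiOH/H2O2 (THF–H2O, 0 °C) removes the auxiliary to give the (2R,3R)-β-hydroxy acid F3. Activation as the mixed anhydride (i-BuOCOCl, N-methylmorpholine, −20 °C) and diazomethane give the (3R,4R)-hydroxy diazoketone F4. Rh2(OAc)4 (1 mol %, CH2Cl2, rt) then closes the ring by intramolecular carbene O–H insertion to ketone 12.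

2. Step 5. Hydrogen may be delivered to the aryl-bearing face of C3, regiocontrol may be incomplete, and the C4–boron/C5–oxygen unit may undergo β-elimination on warming. Fallback, from 9 back to 11: reagent control in place of substrate control. Asymmetric hydroboration with monoisopinocampheylborane (IpcBH2, THF, −25 °C; then NaOH, H2O2) uses the antipode whose own facial preference on 1-substituted cyclopentenes matches the wanted face, expected by analogy to be the reagent from (−)-α-pinene, so that reagent and substrate bias reinforce each other. The intermediate is the alkyl(isopinocampheyl)borane F5, oxidised in the same flask to 11.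

3. Step 7. The benzylic nucleophile may act as a base and enolise the ketone, with loss of the cis configuration at C3 or β-elimination of the ring oxygen, and Wurtz coupling may waste 13 when 14 is formed. Fallback, from 12 to 15: Corey–Chaykovsky epoxidation with dimethylsulfonium methylide (Me3SI, KHMDS, THF, −10 °C) delivers CH2 to C4 anti to the two cis substituents and gives the spiro-epoxide F6 with its oxygen cis to CH2OTBS and aryl. CuI-catalysed opening at the epoxide CH2 with 3,4-dimethoxyphenylmagnesium bromide (THF, −30 °C) then gives 15 without a benzylic Grignard reagent.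

**Further compounds**
F1 | step 2 | (R)-4-benzyl-3-{3-[(tert-butyldimethylsilyl)oxy]propanoyl}oxazolidin-2-one | CC(C)(C)[Si](C)(C)OCCC(=O)N1C(=O)OC[C@H]1Cc1ccccc1
F2 | step 2 | (R)-4-benzyl-3-[(2R,3R)-3-[3,4-bis(benzyloxy)phenyl]-2-{[(tert-butyldimethylsilyl)oxy]methyl}-3-hydroxypropanoyl]oxazolidin-2-one | O[C@@H](c1ccc(OCc2ccccc2)c(OCc2ccccc2)c1)[C@H](C(=O)N1C(=O)OC[C@H]1Cc1ccccc1)CO[Si](C)(C)C(C)(C)C
F3 | step 2 | (2R,3R)-3-[3,4-bis(benzyloxy)phenyl]-2-{[(tert-butyldimethylsilyl)oxy]methyl}-3-hydroxypropanoic acid | O[C@@H](c1ccc(OCc2ccccc2)c(OCc2ccccc2)c1)[C@H](C(=O)O)CO[Si](C)(C)C(C)(C)C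
F4 | step 2 | (3R,4R)-4-[3,4-bis(benzyloxy)phenyl]-3-{[(tert-butyldimethylsilyl)oxy]methyl}-1-diazo-4-hydroxybutan-2-one | O[C@@H](c1ccc(OCc2ccccc2)c(OCc2ccccc2)c1)[C@H](C(=O)C=[N+]=[N-])CO[Si](C)(C)C(C)(C)C
F5 | step 5 | [(3S,4R,5R)-5-[3,4-bis(benzyloxy)phenyl]-4-{[(tert-butyldimethylsilyl)oxy]methyl}oxolan-3-yl](isopinocampheyl)borane, isopinocampheyl group from (−)-α-pinene | C[C@@H]1[C@@H](B[C@@H]3CO[C@@H](c4ccc(OCc5ccccc5)c(OCc5ccccc5)c4)[C@H]3CO[Si](C)(C)C(C)(C)C)C[C@H]2C[C@@H]1C2(C)C
F6 | step 7 | (3S,6R,7R)-6-[3,4-bis(benzyloxy)phenyl]-7-{[(tert-butyldimethylsilyl)oxy]methyl}-1,5-dioxaspiro[2.4]heptane | C1O[C@]12CO[C@@H](c3ccc(OCc4ccccc4)c(OCc4ccccc4)c3)[C@H]2CO[Si](C)(C)C(C)(C)C
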